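**Retrosynthetic overview**
1. Kuwanon C (13) comes from its 7,2',4'-tris-MOM ether 12 by a final acetal cleavage.
2. 12 comes from the 5-O-prenyl flavone 9: the C8 prenyl group is delivered from the C5 oxygen by a Eu(fod)3-catalysed para-Claisen–Cope shift.
3. 9 comes from the open-chain 1,3-diketone 6: ring C is closed through the O1–C2 bond when one of two equivalent aryl prenyl ethers is opened by palladium and its prenyl group is relayed to C3 (proposed new step).
4. 6 comes from ketone 3 and ester 5 by a crossed Claisen condensation; 3 derives from phloroacetophenone 1 (O-MOM, then double O-prenylation) and 5 from methyl 2,4-dihydroxybenzoate 4.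
5. Ring order: rings A and B are bought as arenes; ring C is the only ring made (step 5). Both C-prenyl groups start life as O-prenyl ethers on a symmetric ring A, so no 6- versus 8-regiochemistry question arises before step 6.

Assumption: Kuwanon C has no stereocentre or other stereogenic element, so it is achiral and "single enantiomer" simply means the compound itself; the transient sp3 centres in 7, 8, 10 and 11 are racemic and are erased within the same step.

**Step 1**
Reactants: 1 2,4,6-trihydroxyacetophenone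
Product: 2 1-[2,6-dihydroxy-4-(methoxymethoxy)phenyl]ethanone
Conditions: MOMCl (1.05 equiv), i-Pr2NEt (1.3 equiv), THF, 0 °C
Reagents that add atoms: chloromethyl methyl ether (MOMCl), COCCl
Why: Williamson-type MOM protection, selective because the 4-OH is the only phenol not hydrogen-bonded to the acetyl group and is the most acidic, so one equivalent at 0 °C stops mainly at the mono-ether (the 4,6-bis-ether is removed by chromatography).

**Step 2**
Reactants: 2 1-[2,6-dihydroxy-4-(methoxymethoxy)phenyl]ethanone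
Product: 3 1-[4-(methoxymethoxy)-2,6-bis(3-methylbut-2-enyloxy)phenyl]ethanone
Conditions: prenyl bromide (2.6 equiv), K2CO3 (4 equiv), DMF, 50 °C
Reagents that add atoms: prenyl bromide (1-bromo-3-methylbut-2-ene), CC(C)=CCBr
Why: Williamson ether synthesis in a polar aprotic solvent, which favours O- over C-alkylation of the phenoxides and, with excess reagent and gentle heating, etherifies both chelated hydroxyls while the MOM acetal is inert to base.

**Step 3**
Reactants: 4 methyl 2,4-dihydroxybenzoate
Product: 5 methyl 2,4-bis(methoxymethoxy)benzoate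
Conditions: NaH (2.4 equiv), MOMCl (2.4 equiv), DMF, 0 °C to rt
Reagents that add atoms: chloromethyl methyl ether (MOMCl), COCCl
Why: Williamson-type MOM protection through the sodium phenoxides, the strong base being needed to alkylate the ester-chelated 2-OH as well as the 4-OH.

**Step 4**
Reactants: 3 1-[4-(methoxymethoxy)-2,6-bis(3-methylbut-2-enyloxy)phenyl]ethanone; 5 methyl 2,4-bis(methoxymethoxy)benzoate
Product: 6 1-[2,4-bis(methoxymethoxy)phenyl]-3-[4-(methoxymethoxy)-2,6-bis(3-methylbut-2-enyloxy)phenyl]propane-1,3-dione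
Conditions: LiN(SiMe3)2 (2.5 equiv), THF, −20 °C to rt; then AcOH
Reagents that add atoms: none
Why: Crossed Claisen condensation in which 3 is the only enolisable partner and 5 the only acyl donor, driven to completion by deprotonation of the 1,3-diketone product by the second equivalent of base.

**Step 5**
Reactants: 6 1-[2,4-bis(methoxymethoxy)phenyl]-3-[4-(methoxymethoxy)-2,6-bis(3-methylbut-2-enyloxy)phenyl]propane-1,3-dione
Product: 9 2-[2,4-bis(methoxymethoxy)phenyl]-7-(methoxymethoxy)-3-(3-methylbut-2-enyl)-5-(3-methylbut-2-enyloxy)-4H-chromen-4-one, via C-prenyl diketone 7 (not isolated), via 2-hydroxyflavanone hemiketal 8 (not isolated)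
Conditions: Pd2(dba)3·CHCl3 (2.5 mol %), DPEphos (6 mol %), 1,4-dioxane, 70 °C; then PPTS (10 mol %), 70 °C
Reagents that add atoms: none
Why: Proposed new method: zerovalent palladium ionises one of the two equivalent aryl prenyl ethers of 6 (leaving group: the ortho-acyl phenoxide), the phenoxide deprotonates the 1,3-diketone, and the diketonate attacks the pi-prenyl ligand of the divalent palladium intermediate at its unsubstituted terminus to give the linear C-prenyl diketone 7 with a freed ortho-phenol; that phenol adds to the ring-B ketone (hemiketal 8) and PPTS-assisted loss of water, eased by the electron-rich 2,4-dialkoxyphenyl group, forms the O1–C2 bond and ring C, while a second C-prenylation is blocked sterically and by removal of the acidic CH on ring closure; the closest known reaction type is the Tsuji–Trost deallylation of aryl allyl ethers with 1,3-dicarbonyl scavengers (here the scavenger is part of the substrate and the transferred group is prenyl), followed by the cyclodehydration that ends a Baker–Venkataraman flavone synthesis.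

**Step 6**
Reactants: 9 2-[2,4-bis(methoxymethoxy)phenyl]-7-(methoxymethoxy)-3-(3-methylbut-2-enyl)-5-(3-methylbut-2-enyloxy)-4H-chromen-4-one
Product: 12 2-[2,4-bis(methoxymethoxy)phenyl]-5-hydroxy-7-(methoxymethoxy)-3,8-bis(3-methylbut-2-enyl)-4H-chromen-4-one, via ortho-dienone 10 (not isolated), via para-dienone 11 (not isolated)
Conditions: Eu(fod)3 (10 mol %), NaHCO3, PhCl, 85 °C
Reagents that add atoms: none
Why: Para-Claisen–Cope rearrangement in which trivalent europium chelates the C4 carbonyl and the C5 ether oxygen, the 5-O-prenyl group shifts [3,3] to C6 as a 1,1-dimethylallyl group (10), a second [3,3] Cope shift carries it to C8 with normal prenyl connectivity (11), and enolisation gives the chelated 5-OH phenol, as is precedented for 5-O-prenyl flavonoids carrying a 7-O protecting group.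

**Step 7**
Reactants: 12 2-[2,4-bis(methoxymethoxy)phenyl]-5-hydroxy-7-(methoxymethoxy)-3,8-bis(3-methylbut-2-enyl)-4H-chromen-4-one
Product: 13 Kuwanon C, 2-(2,4-dihydroxyphenyl)-5,7-dihydroxy-3,8-bis(3-methylbut-2-enyl)-4H-chromen-4-one
Conditions: 3 M aq. HCl/MeOH (1:10), 45 °C
Reagents that add atoms: none
Why: Acid-catalysed acetal exchange (MOM ether methanolysis) under dilute, mild conditions of the kind used to unmask 7-hydroxy-8-prenyl flavonoids, kept short and cool so that neither prenyl group cyclises onto a neighbouring phenol.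

**Compound list**
1 | 2,4,6-trihydroxyacetophenone (phloroacetophenone) | CC(=O)c1c(O)cc(O)cc1O | starting material
2 | 1-[2,6-dihydroxy-4-(methoxymethoxy)phenyl]ethanone | CC(=O)c1c(O)cc(OCOC)cc1O | intermediate
3 | 1-[4-(methoxymethoxy)-2,6-bis(3-methylbut-2-enyloxy)phenyl]ethanone | CC(=O)c1c(OCC=C(C)C)cc(OCOC)cc1OCC=C(C)C | intermediate
4 | methyl 2,4-dihydroxybenzoate | COC(=O)c1ccc(O)cc1O | starting material
5 | methyl 2,4-bis(methoxymethoxy)benzoate | COC(=O)c1ccc(OCOC)cc1OCOC | intermediate
6 | 1-[2,4-bis(methoxymethoxy)phenyl]-3-[4-(methoxymethoxy)-2,6-bis(3-methylbut-2-enyloxy)phenyl]propane-1,3-dione (drawn as the diketone; enolised in solution) | COCOc1ccc(C(=O)CC(=O)c2c(OCC=C(C)C)cc(OCOC)cc2OCC=C(C)C)c(OCOC)c1 | intermediate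
7 | 1-[2,4-bis(methoxymethoxy)phenyl]-3-[2-hydroxy-4-(methoxymethoxy)-6-(3-methylbut-2-enyloxy)phenyl]-2-(3-methylbut-2-enyl)propane-1,3-dione (C-prenyl diketone; racemic, formed in the flask) | COCOc1ccc(C(=O)C(CC=C(C)C)C(=O)c2c(O)cc(OCOC)cc2OCC=C(C)C)c(OCOC)c1 | intermediate
8 | 2-[2,4-bis(methoxymethoxy)phenyl]-2-hydroxy-7-(methoxymethoxy)-3-(3-methylbut-2-enyl)-5-(3-methylbut-2-enyloxy)chroman-4-one (hemiketal; diastereomer mixture, formed in the flask) | COCOc1ccc(C2(O)Oc3cc(OCOC)cc(OCC=C(C)C)c3C(=O)C2CC=C(C)C)c(OCOC)c1 | intermediate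
9 | 2-[2,4-bis(methoxymethoxy)phenyl]-7-(methoxymethoxy)-3-(3-methylbut-2-enyl)-5-(3-methylbut-2-enyloxy)-4H-chromen-4-one | COCOc1ccc(-c2oc3cc(OCOC)cc(OCC=C(C)C)c3c(=O)c2CC=C(C)C)c(OCOC)c1 | intermediate
10 | 2-[2,4-bis(methoxymethoxy)phenyl]-7-(methoxymethoxy)-6-(2-methylbut-3-en-2-yl)-3-(3-methylbut-2-enyl)-6H-chromene-4,5-dione (ortho-dienone; racemic, formed in the flask) | COCOc1ccc(C2=C(CC=C(C)C)C(=O)C3=C(O2)C=C(OCOC)C(C(C)(C)C=C)C3=O)c(OCOC)c1 | intermediate
11 | 2-[2,4-bis(methoxymethoxy)phenyl]-7-(methoxymethoxy)-3,8-bis(3-methylbut-2-enyl)-8H-chromene-4,5-dione (para-dienone; racemic, formed in the flask) | COCOc1ccc(C2=C(CC=C(C)C)C(=O)C3=C(O2)C(CC=C(C)C)C(OCOC)=CC3=O)c(OCOC)c1 | intermediate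
12 | 2-[2,4-bis(methoxymethoxy)phenyl]-5-hydroxy-7-(methoxymethoxy)-3,8-bis(3-methylbut-2-enyl)-4H-chromen-4-one | COCOc1ccc(-c2oc3c(CC=C(C)C)c(OCOC)cc(O)c3c(=O)c2CC=C(C)C)c(OCOC)c1 | intermediate
13 | Kuwanon C, 2-(2,4-dihydroxyphenyl)-5,7-dihydroxy-3,8-bis(3-methylbut-2-enyl)-4H-chromen-4-one (achiral) | CC(C)=CCc1c(-c2ccc(O)cc2O)oc2c(CC=C(C)C)c(O)cc(O)c2c1=O | target

**Step count**
Total: 7 steps. Longest linear sequence: 6 steps (1, 2, 4, 5, 6, 7); step 3 is a one-step side branch that joins at step 4.

**Three steps most likely to fail, with fallbacks**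

Step 5 (proposed palladium prenyl relay and ring closure). The risks are slow ionisation of the hindered prenyl ether, loss of the prenyl group as isoprene, branched or double C-prenylation, and further ionisation of the remaining 5-O-prenyl ether. The fallback uses only known chemistry and sets out from compound 2. One equivalent of prenyl bromide (K2CO3, acetone, rt) etherifies a single chelated hydroxyl to give 1-[2-hydroxy-4-(methoxymethoxy)-6-(3-methylbut-2-enyloxy)phenyl]ethanone F1. Claisen condensation of its dianion with ester 5 (LiN(SiMe3)2, 3.5 equiv, THF) gives the ortho-hydroxy diketone 1-[2,4-bis(methoxymethoxy)phenyl]-3-[2-hydroxy-4-(methoxymethoxy)-6-(3-methylbut-2-enyloxy)phenyl]propane-1,3-dione F2. Classical C-alkylation of the diketone carbon with prenyl bromide (1.0 equiv, K2CO3, acetone, 40 °C) then comes back to the route at compound 7, which is closed with PPTS through 8 to the isolated compound 9.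

Step 6 (Claisen–Cope shift). The risks are arrest at the 6-(1,1-dimethylallyl) stage, simple loss of the O-prenyl group, or interference from the C3 prenyl group. The fallback abandons the sigmatropic delivery and sets the ring-A prenyl group by direct nuclear alkylation before ring C exists; it sets out from compound 1 and comes back at compound 13.
- C-Prenylation of 1 (prenyl bromide, DBU, THF, 0 °C to rt; known, modest yield) gives 1-[2,4,6-trihydroxy-3-(3-methylbut-2-enyl)phenyl]ethanone F3.
- MOMCl (2.2 equiv) with i-Pr2NEt protects the two less hindered hydroxyls and leaves the hydroxyl flanked by the prenyl and acetyl groups, giving 1-[2-hydroxy-4,6-bis(methoxymethoxy)-3-(3-methylbut-2-enyl)phenyl]ethanone F4.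
- Claisen condensation with 5 (LiN(SiMe3)2, THF) gives 1-[2,4-bis(methoxymethoxy)phenyl]-3-[2-hydroxy-4,6-bis(methoxymethoxy)-3-(3-methylbut-2-enyl)phenyl]propane-1,3-dione F5.
- Prenyl bromide with K2CO3 in acetone gives the C-prenyl diketone 1-[2,4-bis(methoxymethoxy)phenyl]-3-[2-hydroxy-4,6-bis(methoxymethoxy)-3-(3-methylbut-2-enyl)phenyl]-2-(3-methylbut-2-enyl)propane-1,3-dione F6.
- PPTS closes F6 through the hemiketal 2-[2,4-bis(methoxymethoxy)phenyl]-2-hydroxy-5,7-bis(methoxymethoxy)-3,8-bis(3-methylbut-2-enyl)chroman-4-one F7 to 2-[2,4-bis(methoxymethoxy)phenyl]-5,7-bis(methoxymethoxy)-3,8-bis(3-methylbut-2-enyl)-4H-chromen-4-one F8.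
- HCl/MeOH as in step 7 converts F8 into compound 13.

Step 7 (acid deprotection beside two prenyl groups). The risk is acid-induced chroman formation between the 7-OH and the C8 prenyl group, or addition of methanol to the alkenes. The fallback replaces Brønsted-acid solvolysis by a protecting-group exchange under buffered conditions and sets out from compound 12. TMSOTf with 2,2'-bipyridyl in CH3CN (0 °C to rt) converts the three aryl MOM ethers, and the free 5-OH, into trimethylsilyl ethers, giving 2-[2,4-bis(trimethylsilyloxy)phenyl]-3,8-bis(3-methylbut-2-enyl)-5,7-bis(trimethylsilyloxy)-4H-chromen-4-one F9. Stirring F9 in THF/water at rt hydrolyses the silyl ethers and comes back to the route at compound 13.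

**Further compounds**
F1 | step 5 | 1-[2-hydroxy-4-(methoxymethoxy)-6-(3-methylbut-2-enyloxy)phenyl]ethanone | CC(=O)c1c(O)cc(OCOC)cc1OCC=C(C)C
F2 | step 5 | 1-[2,4-bis(methoxymethoxy)phenyl]-3-[2-hydroxy-4-(methoxymethoxy)-6-(3-methylbut-2-enyloxy)phenyl]propane-1,3-dione | COCOc1ccc(C(=O)CC(=O)c2c(O)cc(OCOC)cc2OCC=C(C)C)c(OCOC)c1
F3 | step 6 | 1-[2,4,6-trihydroxy-3-(3-methylbut-2-enyl)phenyl]ethanone | CC(=O)c1c(O)cc(O)c(CC=C(C)C)c1O
F4 | step 6 | 1-[2-hydroxy-4,6-bis(methoxymethoxy)-3-(3-methylbut-2-enyl)phenyl]ethanone | CC(=O)c1c(OCOC)cc(OCOC)c(CC=C(C)C)c1O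
F5 | step 6 | 1-[2,4-bis(methoxymethoxy)phenyl]-3-[2-hydroxy-4,6-bis(methoxymethoxy)-3-(3-methylbut-2-enyl)phenyl]propane-1,3-dione | COCOc1ccc(C(=O)CC(=O)c2c(OCOC)cc(OCOC)c(CC=C(C)C)c2O)c(OCOC)c1
F6 | step 6 | 1-[2,4-bis(methoxymethoxy)phenyl]-3-[2-hydroxy-4,6-bis(methoxymethoxy)-3-(3-methylbut-2-enyl)phenyl]-2-(3-methylbut-2-enyl)propane-1,3-dione | COCOc1ccc(C(=O)C(CC=C(C)C)C(=O)c2c(OCOC)cc(OCOC)c(CC=C(C)C)c2O)c(OCOC)c1
F7 | step 6 | 2-[2,4-bis(methoxymethoxy)phenyl]-2-hydroxy-5,7-bis(methoxymethoxy)-3,8-bis(3-methylbut-2-enyl)chroman-4-one | COCOc1ccc(C2(O)Oc3c(CC=C(C)C)c(OCOC)cc(OCOC)c3C(=O)C2CC=C(C)C)c(OCOC)c1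
F8 | step 6 | 2-[2,4-bis(methoxymethoxy)phenyl]-5,7-bis(methoxymethoxy)-3,8-bis(3-methylbut-2-enyl)-4H-chromen-4-one | COCOc1ccc(-c2oc3c(CC=C(C)C)c(OCOC)cc(OCOC)c3c(=O)c2CC=C(C)C)c(OCOC)c1
F9 | step 7 | 2-[2,4-bis(trimethylsilyloxy)phenyl]-3,8-bis(3-methylbut-2-enyl)-5,7-bis(trimethylsilyloxy)-4H-chromen-4-one | CC(C)=CCc1c(-c2ccc(O[Si](C)(C)C)cc2O[Si](C)(C)C)oc2c(CC=C(C)C)c(O[Si](C)(C)C)cc(O[Si](C)(C)C)c2c1=O
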